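(The earlier runs and the new flask come from a simulation on assumed constants; the scatter is artificial.)

I want to know how much D is gone from the flask at its asked time, how much Z stands, and whether anything is still moving.

| setting | south | north-west | flask |
|---|---|---|---|
| D | 0.20 M | 0.20 M | 0.20 M |
| X | 0.20 M | 0.20 M | 0.200 M |
| L | 0.67 mM (in portions, 3) | 1.5 mM (in portions, 3) | 1.0 mM (in portions, 3) |
| remark | run made earlier; portions every 1.0 h | run made earlier; portions every 1.0 h | the portions of L follow each other after 1.0 h, the first at the start |
| time |  |  | 15 h |

| run | time / h | D / % | Z / % |
|---|---|---|---|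
| south | 2.00 | 95.8 | 4.5 |
| south | 4.00 | 91.1 | 9.4 |
| south | 6.00 | 87.5 | 12.8 |
| south | 8.00 | 83.4 | 16.0 |
| south | 10.0 | 80.5 | 19.2 |
| south | 12.0 | 77.3 | 22.6 |
| north-west | 1.00 | 96.3 | 4.0 |
| north-west | 1.50 | 93.7 | 6.5 |
| north-west | 2.50 | 87.6 | 11.3 |
| north-west | 4.00 | 80.4 | 18.1 |
| north-west | 8.00 | 69.3 | 31.2 |
| north-west | 12.0 | 59.8 | 40.3 |

(readings scatter by 0.5 percentage points)

- why nothing more happens at 15 h, or that something still does (all of D has reacted / it is still moving / no working catalyst is left / forward and back rates have come level / X has run out first)
- part of the D gone at 15 h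
- the Z standing at 15 h, as a percentage of the D charged

- the analysis behind the earlier runs scatters by 0.5 percentage points, standard deviation
- the reaction counts as stopped when no species that holds the D changes by six tenths of a point or more over the second half of the time

First, what does Z tell me beyond D? At 12.0 h in the north-west run, D and Z add up to 100 %, so I read Z as the D that has gone.

Next, how does the speed follow L? D and X are charged equal, so a rate following both at fixed L, with the two used one for one, puts the reciprocal of the fraction of D left on a straight line in time. From 4.00 h to 12.0 h, past the last portion, that reciprocal rises per hour and per mM of L by 0.0366 /h/mM in the south run and 0.0357 /h/mM in the north-west run. Their mean, 0.0361 /h/mM, I call the climb: an apparent second-order constant per mM of L.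

That is the late end; what about the start, while portions still arrive? There I read what stands at 4.00 h: the reciprocal has passed its starting value per mM by 0.146 /mM and 0.163 /mM, mean 0.154 /mM.

Joining both ends for this flask, I reckon 64.4 % of D left at 15 h, so 35.6 % is gone, and I read the same figure for Z. At half the time I get 78.1 %, a drop of 14 percentage points, far above the scatter, so it is still moving.

The forecast, close to mine but a little lower, says it is still moving, with 35.4 % of D gone (32.5 % to 38.5 %) and Z at 35.4 % (32.5 % to 38.5 %), noting “Neither run shows a plateau”.

The flask gives: it is still moving, 35.8 % of D gone, Z at 35.6 %.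

    D + L ⇌ G (K = 8.60 /M, k = 12.0 /M/min)
    X + G ⇌ Q (K = 1.80 /M, k = 14.0 /M/min)
    Q → L + Z (k = 2.70 /min)
    X ⇌ J (K = 2.80, k = 0.00960 /min)

In this flask X trades with J, and that step by itself, both ways together, has a relaxation half-life of 0.887 h, much shorter than the 15 h asked. At 15.0 h this flask holds 15 % of its X charge still unbound, less than the 64 % of its D charge, with J at 0.0981 M.

For a second flask, the same but with 0.0040 M of L, the same head and climb give me 31.2 % of D left at 15 h; that second flask gives 29.2 %, with Z at 70.2 %.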